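Early in a run the catalyst takes up substrate first and product comes later, so the useful rate is read after that start. The question is what stands in grey and violet at the end.

| setting | midnight | summer | grey | violet |
|---|---|---|---|---|
| left-handed substrate | 0.80 M | 0.40 M | 0.80 M | 0.80 M |
| right-handed substrate | 0.80 M | 0.40 M | 0.80 M | 0.80 M |
| solid reagent | 2.4 M | 2.4 M | 2.40 M | 0.600 M |
| free catalyst | 120 mM | 80 mM | 80 mM | 80 mM |
| remark | run made earlier | run made earlier |  |  |
| time |  |  | 50 min | 50 min |

| run | time / min | right-handed substrate / % | left-handed substrate / % | left-handed product / % |
|---|---|---|---|---|
| midnight | 0.833 | 49.1 | 44.9 | 0 |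
| midnight | 1.33 | 49.1 | 43.0 | 0 |
| midnight | 2.00 | 48.5 | 43.4 | 0.8 |
| midnight | 4.00 | 49.3 | 40.4 | 4.5 |
| midnight | 6.00 | 48.3 | 37.8 | 8.1 |
| midnight | 10.0 | 48.3 | 29.5 | 15.9 |
| summer | 1.50 | 48.9 | 43.1 | 0.6 |
| summer | 3.00 | 48.2 | 40.3 | 2.8 |
| summer | 5.00 | 48.6 | 37.8 | 7.4 |
| summer | 6.00 | 48.9 | 36.1 | 9.8 |
| summer | 8.00 | 48.7 | 31.0 | 14.1 |
| summer | 10.0 | 47.7 | 26.7 | 19.9 |

(standard deviation of a reading: 0.5 percentage points)
- free catalyst is single-handed; left-handed substrate and right-handed substrate are mirror images of each other, charged as a racemate, each of them at the stated concentration
- solid, in amounts per volume of the solution: solid reagent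
- the earlier runs were read with a standard deviation of 0.5 percentage points
- steps that have been proposed: free catalyst + left-handed substrate <-> catalyst intermediate A; free catalyst + right-handed substrate <-> catalyst intermediate B; partner + catalyst intermediate A -> free catalyst + left-handed product; partner + catalyst intermediate B -> free catalyst + right-handed product; partner + free catalyst -> spent catalyst A; 2 free catalyst -> spent catalyst B; solid reagent <-> partner
- at the start none of the solid reagent is in solution
- an excess is the difference of the two amounts in percent of their sum
- an excess is below zero if the other one leads
- which of the two ends with the higher excess of right-handed substrate over left-handed substrate among what is left of the two ("neither" if they lie within 2 percentage points) (grey / violet / neither)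
- excess of right-handed substrate over left-handed substrate among what is left of the two at the end, grey
- excess of right-handed substrate over left-handed substrate among what is left of the two at the end, violet

1. In the midnight run, at 0.833 min, the left-handed substrate reads 44.9% of the two substrates charged and the right-handed 49.1%, with left-handed product at 0%. After that, product climbs steadily.

2. The right-handed substrate still reads 48.3% at 10.0 min, so I hold it at its charge c and reckon just the small thing, the product p taken from the left-handed side. The excess is then p / (c + c − p).

3. From 4.00 min to 10.0 min, the midnight run gives a turnover rate (turnover frequency), meaning product made per minute for each catalyst charged, of 0.253 /min. The summer run, with other charges, reads 0.250 /min from 5.00 min to 10.0 min, about the same as the midnight reading.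

4. Over 50 min, this rate on 80 mM of catalyst allows 1.01 M of product, if it lasts. But each product also costs one left-handed substrate and one partner, and partner comes from the solid reagent. In this reckoning I take the smallest of these three ceilings.

5. In grey the smallest ceiling is the left-handed charge, so p is 0.800 M and I expect an excess of 100%. In violet I take the solid reagent as the limiting reagent, so p is 0.600 M and I expect an excess of 60.0%.

The forecast, which differs from this reckoning on both excesses, named grey, with 68% for grey and 50% for violet, and said of violet: “This assumes saturation, not partner proportional to solid”.

The flasks give grey as the higher, with 86.0% for grey and 53.8% for violet.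

    free catalyst + left-handed substrate ⇌ catalyst intermediate A (K = 12.2 /M, k = 6.43 /M/min)
    free catalyst + right-handed substrate ⇌ catalyst intermediate B (K = 1.43 /M, k = 22.2 /M/min)
    partner + catalyst intermediate A → free catalyst + left-handed product (k = 1.27 /M/min)
    partner + catalyst intermediate B → free catalyst + right-handed product (k = 0.0146 /M/min)
    partner + free catalyst → spent catalyst A (k = 0.0803 /M/min)
    2 free catalyst → spent catalyst B (k = 0.683 /M/min)
    solid reagent ⇌ partner, rate k7*(cs7 - [partner]) while solid is left; crystals form when [partner] > cs7 (solubility = 0.690 M, k = 0.153 /min)

The difference in solid reagent is the main reason for the gap: with grey's charge, violet gives 86.0% instead of 53.8%. Grey's product of 46.1% means 0.184 /min on average over the run, less than the turnover rate, and at the end spent catalyst A and B hold 39.3% and 20.3% of the catalyst charged.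

A neighbour of grey charged with 0.048 M of free catalyst has a rate ceiling of 0.608 M, below the left-handed charge, so the reckoning gives 61.3%. The computed result is 63.0%.

The earlier runs and the new flask were computed with constants of no real substance, noise included.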